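**Strategy.** The plan rests on making the C2–O–C5 hemiketal bridge of the 11-oxabicyclo[6.2.1]undecane core one oxygen too long. The nine-membered oxonane ring (C1, C2, O, C5–C10) is first built as the ten-membered 1,2-dioxa ring of a bicyclic peroxyhemiketal. Its O–O bridge is laid across a 2-oxogermacra-4,10(14),11(13)-trienolide by a Schenck ene reaction at the C4=C5 olefin. The key step exploits the weak O–O bond next to hemiketal carbon C2: triphenylphosphine removes one oxygen, contracting the dioxa ring to the oxonane and the 1,2-dioxane to the tetrahydrofuran in one operation. The macrocycle comes from a chromium-mediated closure of a bromomethylbutenolide aldehyde that relays C6 to C7 and C8.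

Key step: step 16

Numbering: germacrane numbering is used throughout (C2 hemiketal carbon, C5 ether CH, C6 lactone CH–O, C7, C8 CH–O-tigloyl, C10=C14 and C4=C15 methylenes, C11–C13 methylene-lactone carbons).

Assumption: the (S,S)-ProPhenol–zinc catalyst is taken to deliver the 4R carbinol 17 (C6, S in the target); should its facial sense be the opposite, the (R,R) ligand is used instead.

Step 1
Reactants: 1 1,3-dithiane; 2 3-bromo-1-(trimethylsilyl)prop-1-yne
Product: 4 2-[3-(trimethylsilyl)prop-2-yn-1-yl]-1,3-dithiane, via 2-lithio-1,3-dithiane 3 (not isolated)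
Conditions: n-BuLi, THF, −30 °C; then 2, −78 → 0 °C
Reagents that add atoms: none
Why: Corey–Seebach umpolung, in which the lithiated dithiane (future C2) is alkylated by SN2 at the propargylic bromide (future C3–C5), the silyl cap preventing acetylide formation and SN2' attack.

Step 2
Reactants: 4 2-[3-(trimethylsilyl)prop-2-yn-1-yl]-1,3-dithiane; 5 2,3-dibromoprop-1-ene
Product: 7 2-(2-bromoprop-2-en-1-yl)-2-[3-(trimethylsilyl)prop-2-yn-1-yl]-1,3-dithiane, via lithiated dithiane 6 (not isolated)
Conditions: n-BuLi, THF, −30 °C; then 5, −78 °C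
Reagents that add atoms: none
Why: Second Corey–Seebach alkylation, in which the tertiary dithianyl anion displaces only the allylic bromide (C1) because the vinylic bromide (C10) is inert to SN2.

Step 3
Reactants: 7 2-(2-bromoprop-2-en-1-yl)-2-[3-(trimethylsilyl)prop-2-yn-1-yl]-1,3-dithiane; 8 oxirane
Product: 11 tert-butyldimethylsilyl ether of 3-methylidene-4-{2-[3-(trimethylsilyl)prop-2-yn-1-yl]-1,3-dithian-2-yl}butan-1-ol, via vinyllithium 9 (not isolated), via lithium alkoxide 10 (not isolated)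
Conditions: t-BuLi (2 equiv), THF, −78 °C; 8, −78 → 0 °C; then TBSCl, HMPA, 0 °C → rt
Reagents that add atoms: tert-butyldimethylsilyl chloride CC(C)(C)[Si](C)(C)Cl
Why: Bromine–lithium exchange should give the 1,1-disubstituted vinyllithium, which opens oxirane (adding C9 and C8), and the lithium alkoxide is silylated in the same flask.

Step 4
Reactants: 11 tert-butyldimethylsilyl ether of 3-methylidene-4-{2-[3-(trimethylsilyl)prop-2-yn-1-yl]-1,3-dithian-2-yl}butan-1-ol
Product: 12 tert-butyldimethylsilyl ether of 3-methylidene-4-[2-(prop-2-yn-1-yl)-1,3-dithian-2-yl]butan-1-ol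
Conditions: K2CO3, MeOH, rt
Reagents that add atoms: none
Why: Carbonate-mediated methanolysis cleaves the alkynyl C–Si bond (protodesilylation) and leaves the O-silyl ether untouched.

Step 5
Reactants: 12 tert-butyldimethylsilyl ether of 3-methylidene-4-[2-(prop-2-yn-1-yl)-1,3-dithian-2-yl]butan-1-ol
Product: 14 (2E)-3-methyl-4-{2-[4-(tert-butyldimethylsilyloxy)-2-methylidenebutyl]-1,3-dithian-2-yl}but-2-en-1-ol, via alkenylalane 13 (not isolated)
Conditions: Me3Al, Cp2ZrCl2 (cat.), CH2Cl2, 0 °C → rt; then n-BuLi, THF, −78 °C; (CH2O)n, rt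
Reagents that add atoms: trimethylaluminium C[Al](C)C; paraformaldehyde (as formaldehyde) C=O
Why: Negishi zirconium-catalysed carboalumination adds methyl and aluminium syn across the terminal alkyne with methyl (C15) on the internal carbon, and hydroxymethylation of the alkenylalanate with retention (adding C6) should fix the 4E trisubstituted olefin.

Step 6
Reactants: 14 (2E)-3-methyl-4-{2-[4-(tert-butyldimethylsilyloxy)-2-methylidenebutyl]-1,3-dithian-2-yl}but-2-en-1-ol
Product: 15 (2E)-3-methyl-4-{2-[4-(tert-butyldimethylsilyloxy)-2-methylidenebutyl]-1,3-dithian-2-yl}but-2-enal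
Conditions: MnO2, CH2Cl2, rt
Reagents that add atoms: none
Why: Manganese dioxide oxidises only the allylic alcohol and should leave the dithiane, the silyl ether and the olefin geometry intact.

Step 7
Reactants: 15 (2E)-3-methyl-4-{2-[4-(tert-butyldimethylsilyloxy)-2-methylidenebutyl]-1,3-dithian-2-yl}but-2-enal; 16 methyl propiolate
Product: 17 methyl (4R,5E)-4-hydroxy-6-methyl-7-{2-[4-(tert-butyldimethylsilyloxy)-2-methylidenebutyl]-1,3-dithian-2-yl}hept-5-en-2-ynoate
Conditions: 16, Me2Zn, (S,S)-ProPhenol (cat.), Ph3P=O (cat.), toluene, 4 °C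
Reagents that add atoms: none
Why: ProPhenol/zinc-catalysed asymmetric alkynylation of an enal, in which the dinuclear zinc catalyst selects the aldehyde face and sets C6, the only stereocentre of the route that is fixed by a catalyst (it adds C7, C11 and C12).

Step 8
Reactants: 17 methyl (4R,5E)-4-hydroxy-6-methyl-7-{2-[4-(tert-butyldimethylsilyloxy)-2-methylidenebutyl]-1,3-dithian-2-yl}hept-5-en-2-ynoate
Product: 20 (5R)-3-(hydroxymethyl)-5-[(1E)-2-methyl-3-{2-[4-(tert-butyldimethylsilyloxy)-2-methylidenebutyl]-1,3-dithian-2-yl}prop-1-en-1-yl]furan-2(5H)-one, via vinylalane 18 (not isolated), via hydroxy ester 19 (not isolated)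
Conditions: DIBAL-H, NMO, THF, 0 °C; HCHO (from cracked paraformaldehyde), −78 °C → rt; aq. citric acid work-up
Reagents that add atoms: formaldehyde C=O
Why: Conjugate syn-hydroalumination of the ynoate (vinylalumination) puts aluminium on C11 and hydrogen on C7, the vinylalane is trapped by formaldehyde (adding C13, a Baylis–Hillman-type adduct), and the resulting Z hydroxy ester should lactonise to the butenolide without touching C6.

Step 9
Reactants: 20 (5R)-3-(hydroxymethyl)-5-[(1E)-2-methyl-3-{2-[4-(tert-butyldimethylsilyloxy)-2-methylidenebutyl]-1,3-dithian-2-yl}prop-1-en-1-yl]furan-2(5H)-one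
Product: 21 (5R)-3-(bromomethyl)-5-[(1E)-2-methyl-3-{2-[4-(tert-butyldimethylsilyloxy)-2-methylidenebutyl]-1,3-dithian-2-yl}prop-1-en-1-yl]furan-2(5H)-one
Conditions: CBr4, PPh3, CH2Cl2, 0 °C
Reagents that add atoms: carbon tetrabromide BrC(Br)(Br)Br
Why: Appel bromination of the only free (primary allylic) alcohol under neutral conditions, which should not epimerise the doubly allylic γ-position C6 of the butenolide.

Step 10
Reactants: 21 (5R)-3-(bromomethyl)-5-[(1E)-2-methyl-3-{2-[4-(tert-butyldimethylsilyloxy)-2-methylidenebutyl]-1,3-dithian-2-yl}prop-1-en-1-yl]furan-2(5H)-one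
Product: 22 (5R)-3-(bromomethyl)-5-[(1E)-3-{2-(4-hydroxy-2-methylidenebutyl)-1,3-dithian-2-yl}-2-methylprop-1-en-1-yl]furan-2(5H)-one
Conditions: aq. HF, MeCN, 0 °C
Reagents that add atoms: none
Why: Acidic fluoride cleaves the primary silyl ether, and the allylic bromide, the dithiane and the base-sensitive butenolide should tolerate these conditions.

Step 11
Reactants: 22 (5R)-3-(bromomethyl)-5-[(1E)-3-{2-(4-hydroxy-2-methylidenebutyl)-1,3-dithian-2-yl}-2-methylprop-1-en-1-yl]furan-2(5H)-one
Product: 23 3-methylidene-4-[2-{(2E)-3-[(2R)-4-(bromomethyl)-5-oxo-2,5-dihydrofuran-2-yl]-2-methylprop-2-en-1-yl}-1,3-dithian-2-yl]butanal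
Conditions: Dess–Martin periodinane, CH2Cl2, 0 °C; used directly
Reagents that add atoms: none
Why: Dess–Martin oxidation gives the β,γ-unsaturated C8 aldehyde under non-basic conditions, so the 1,1-disubstituted olefin should not move into conjugation.

Step 12
Reactants: 23 3-methylidene-4-[2-{(2E)-3-[(2R)-4-(bromomethyl)-5-oxo-2,5-dihydrofuran-2-yl]-2-methylprop-2-en-1-yl}-1,3-dithian-2-yl]butanal
Product: 25 2,2-(propane-1,3-diyldisulfanediyl)-8α-hydroxygermacra-4E,10(14),11(13)-trien-12,6α-olide (6βH,7αH,8βH), via allylchromium species 24 (not isolated)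
Conditions: CrCl2 (excess), THF, high dilution (slow addition of 23), rt
Reagents that add atoms: none
Why: Intramolecular Nozaki–Hiyama (Barbier-type) allylation, in which the 2-(acyl)allylchromium adds through its γ-carbon C7 to the C8 aldehyde in a chair transition state, anti to the C6 side chain (6,7-trans lactone) and with the aldehyde residue equatorial (7,8-anti, 8α-OH), which moves the olefin to C11(13) and closes the ten-membered ring with help from the gem-disubstituted dithiane.

Step 13
Reactants: 25 2,2-(propane-1,3-diyldisulfanediyl)-8α-hydroxygermacra-4E,10(14),11(13)-trien-12,6α-olide; 26 tigloyl chloride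
Product: 27 2,2-(propane-1,3-diyldisulfanediyl)-8α-tigloyloxygermacra-4E,10(14),11(13)-trien-12,6α-olide
Conditions: 26, pyridine, DMAP (cat.), CH2Cl2, 0 °C → rt
Reagents that add atoms: none
Why: DMAP-catalysed acylation of the secondary 8α-alcohol with retention at C8, the E (tiglate) geometry being the stable one.

Step 14
Reactants: 27 2,2-(propane-1,3-diyldisulfanediyl)-8α-tigloyloxygermacra-4E,10(14),11(13)-trien-12,6α-olide
Product: 28 2-oxo-8α-tigloyloxygermacra-4E,10(14),11(13)-trien-12,6α-olide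
Conditions: PhI(OCOCF3)2, MeCN–H2O 9:1, 0 °C
Reagents that add atoms: water O
Why: Hypervalent-iodine oxidative dethioacetalisation should unmask the C2 ketone within minutes, faster than any reaction at the olefins, and must precede singlet oxygen, which would oxidise sulfur.

Step 15
Reactants: 28 2-oxo-8α-tigloyloxygermacra-4E,10(14),11(13)-trien-12,6α-olide
Product: 30 2α-hydroxy-2β,5β-epidioxy-8α-tigloyloxygermacra-4(15),10(14),11(13)-trien-12,6α-olide (bicyclic 1,2-dioxan-3-ol), via hydroperoxide 29 (not isolated)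
Conditions: O2, tetraphenylporphyrin (cat.), visible light, CH2Cl2, −20 °C
Reagents that add atoms: dioxygen O=O
Why: Schenck ene reaction, in which singlet oxygen attacks the only electron-rich olefin (C4=C5) from the outer face of the E-cyclodecene (syn to O6, with H6 in the olefin plane), bonds to C5 and takes hydrogen from C15 on the disubstituted side (cis effect), after which the 5β-hydroperoxide adds across the ring to the C2 ketone to give the peroxyhemiketal.

Step 16
Reactants: 30 2α-hydroxy-2β,5β-epidioxy-8α-tigloyloxygermacra-4(15),10(14),11(13)-trien-12,6α-olide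
Product: 31 2α-hydroxy-2β,5β-epoxy-8α-tigloyloxygermacra-4(15),10(14),11(13)-trien-12,6α-olide (CNP0307443.2)
Conditions: PPh3 (1 equiv), CH2Cl2, 0 °C
Reagents that add atoms: none
Why: Triphenylphosphine attacks the peroxide oxygen on the C2 side (equivalently the terminal oxygen of the open hydroperoxide), and the alkoxyphosphonium/alkoxide pair collapses with loss of Ph3P=O to the C5 alkoxide and the C2 carbonyl, which recombine at once to the hemiketal. The closest known reaction type is the phosphine deoxygenation of cyclic peroxides and peroxyketals (1,2-dioxanes to tetrahydrofurans, hydroperoxides to alcohols). Both new rings arise by contraction: the 1,2-dioxane becomes the tetrahydrofuran by 5-exo-trig addition of O5 to C2=O, and the ten-membered dioxa ring thereby becomes the nine-membered oxonane. The hemiketal centre C2 is re-formed under the geometric control of the cis-2,5 bridge across the carbocycle (only the 2β,5β-epoxy, 2α-hydroxy arrangement can close), while C5 keeps its configuration because the C5–O bond is never broken. The step needs chemoselective O–O reduction beside the phosphine-sensitive α-methylene lactone, which should be secured by the much faster reaction of P(III) with peroxides at 0 °C and by using one equivalent.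

**Compound list**

1 | 1,3-dithiane | C1CSCSC1 | starting material
2 | 3-bromo-1-(trimethylsilyl)prop-1-yne | C[Si](C)(C)C#CCBr | starting material
3 | 2-lithio-1,3-dithiane | [Li]C1SCCCS1 | intermediate
4 | 2-[3-(trimethylsilyl)prop-2-yn-1-yl]-1,3-dithiane | C[Si](C)(C)C#CCC1SCCCS1 | intermediate
5 | 2,3-dibromoprop-1-ene | C=C(Br)CBr | starting material
6 | 2-lithio-2-[3-(trimethylsilyl)prop-2-yn-1-yl]-1,3-dithiane | C[Si](C)(C)C#CCC1([Li])SCCCS1 | intermediate
7 | 2-(2-bromoprop-2-en-1-yl)-2-[3-(trimethylsilyl)prop-2-yn-1-yl]-1,3-dithiane | C[Si](C)(C)C#CCC1(CC(Br)=C)SCCCS1 | intermediate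
8 | oxirane | C1CO1 | starting material
9 | 2-(2-lithioprop-2-en-1-yl)-2-[3-(trimethylsilyl)prop-2-yn-1-yl]-1,3-dithiane | C[Si](C)(C)C#CCC1(CC([Li])=C)SCCCS1 | intermediate
10 | lithium 3-methylidene-4-{2-[3-(trimethylsilyl)prop-2-yn-1-yl]-1,3-dithian-2-yl}butan-1-olate | C[Si](C)(C)C#CCC1(CC(=C)CCO[Li])SCCCS1 | intermediate
11 | tert-butyldimethylsilyl ether of 3-methylidene-4-{2-[3-(trimethylsilyl)prop-2-yn-1-yl]-1,3-dithian-2-yl}butan-1-ol | C[Si](C)(C)C#CCC1(CC(=C)CCO[Si](C)(C)C(C)(C)C)SCCCS1 | intermediate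
12 | tert-butyldimethylsilyl ether of 3-methylidene-4-[2-(prop-2-yn-1-yl)-1,3-dithian-2-yl]butan-1-ol | C#CCC1(CC(=C)CCO[Si](C)(C)C(C)(C)C)SCCCS1 | intermediate
13 | dimethyl[(1E)-2-methyl-3-{2-[4-(tert-butyldimethylsilyloxy)-2-methylidenebutyl]-1,3-dithian-2-yl}prop-1-en-1-yl]alane | C[Al](C)/C=C(\C)CC1(CC(=C)CCO[Si](C)(C)C(C)(C)C)SCCCS1 | intermediate
14 | (2E)-3-methyl-4-{2-[4-(tert-butyldimethylsilyloxy)-2-methylidenebutyl]-1,3-dithian-2-yl}but-2-en-1-ol | OC/C=C(\C)CC1(CC(=C)CCO[Si](C)(C)C(C)(C)C)SCCCS1 | intermediate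
15 | (2E)-3-methyl-4-{2-[4-(tert-butyldimethylsilyloxy)-2-methylidenebutyl]-1,3-dithian-2-yl}but-2-enal | O=C/C=C(\C)CC1(CC(=C)CCO[Si](C)(C)C(C)(C)C)SCCCS1 | intermediate
16 | methyl propiolate (methyl prop-2-ynoate) | C#CC(=O)OC | starting material
17 | methyl (4R,5E)-4-hydroxy-6-methyl-7-{2-[4-(tert-butyldimethylsilyloxy)-2-methylidenebutyl]-1,3-dithian-2-yl}hept-5-en-2-ynoate | COC(=O)C#C[C@H](O)/C=C(\C)CC1(CC(=C)CCO[Si](C)(C)C(C)(C)C)SCCCS1 | intermediate
18 | vinylalane: methyl (2E,4R,5E)-2-(diisobutylalanyl)-4-(diisobutylalanyloxy)-6-methyl-7-{2-[4-(tert-butyldimethylsilyloxy)-2-methylidenebutyl]-1,3-dithian-2-yl}hepta-2,5-dienoate | COC(=O)/C(=C\[C@H](O[Al](CC(C)C)CC(C)C)/C=C(\C)CC1(CC(=C)CCO[Si](C)(C)C(C)(C)C)SCCCS1)[Al](CC(C)C)CC(C)C | intermediate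
19 | methyl (2Z,4R,5E)-4-hydroxy-2-(hydroxymethyl)-6-methyl-7-{2-[4-(tert-butyldimethylsilyloxy)-2-methylidenebutyl]-1,3-dithian-2-yl}hepta-2,5-dienoate | COC(=O)/C(CO)=C\[C@H](O)/C=C(\C)CC1(CC(=C)CCO[Si](C)(C)C(C)(C)C)SCCCS1 | intermediate
20 | (5R)-3-(hydroxymethyl)-5-[(1E)-2-methyl-3-{2-[4-(tert-butyldimethylsilyloxy)-2-methylidenebutyl]-1,3-dithian-2-yl}prop-1-en-1-yl]furan-2(5H)-one | O=C1O[C@H](/C=C(\C)CC2(CC(=C)CCO[Si](C)(C)C(C)(C)C)SCCCS2)C=C1CO | intermediate
21 | (5R)-3-(bromomethyl)-5-[(1E)-2-methyl-3-{2-[4-(tert-butyldimethylsilyloxy)-2-methylidenebutyl]-1,3-dithian-2-yl}prop-1-en-1-yl]furan-2(5H)-one | O=C1O[C@H](/C=C(\C)CC2(CC(=C)CCO[Si](C)(C)C(C)(C)C)SCCCS2)C=C1CBr | intermediate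
22 | (5R)-3-(bromomethyl)-5-[(1E)-3-{2-(4-hydroxy-2-methylidenebutyl)-1,3-dithian-2-yl}-2-methylprop-1-en-1-yl]furan-2(5H)-one | O=C1O[C@H](/C=C(\C)CC2(CC(=C)CCO)SCCCS2)C=C1CBr | intermediate
23 | 3-methylidene-4-[2-{(2E)-3-[(2R)-4-(bromomethyl)-5-oxo-2,5-dihydrofuran-2-yl]-2-methylprop-2-en-1-yl}-1,3-dithian-2-yl]butanal | O=C1O[C@H](/C=C(\C)CC2(CC(=C)CC=O)SCCCS2)C=C1CBr | intermediate
24 | allylchromium(III) dichloride derived from 23 (CrCl2 in place of Br) | O=C1O[C@H](/C=C(\C)CC2(CC(=C)CC=O)SCCCS2)C=C1C[Cr](Cl)Cl | intermediate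
25 | 2,2-(propane-1,3-diyldisulfanediyl)-8α-hydroxygermacra-4E,10(14),11(13)-trien-12,6α-olide (6βH,7αH,8βH) | C=C1C[C@H](O)[C@H]2C(=C)C(=O)O[C@@H]2/C=C(\C)CC2(C1)SCCCS2 | intermediate
26 | tigloyl chloride [(2E)-2-methylbut-2-enoyl chloride] | C/C=C(\C)C(Cl)=O | starting material
27 | 2,2-(propane-1,3-diyldisulfanediyl)-8α-tigloyloxygermacra-4E,10(14),11(13)-trien-12,6α-olide | C=C1C[C@H](OC(=O)/C(C)=C/C)[C@H]2C(=C)C(=O)O[C@@H]2/C=C(\C)CC2(C1)SCCCS2 | intermediate
28 | 2-oxo-8α-tigloyloxygermacra-4E,10(14),11(13)-trien-12,6α-olide | C=C1C[C@H](OC(=O)/C(C)=C/C)[C@H]2C(=C)C(=O)O[C@@H]2/C=C(\C)CC(=O)C1 | intermediate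
29 | 5β-hydroperoxy-2-oxo-8α-tigloyloxygermacra-4(15),10(14),11(13)-trien-12,6α-olide | C=C1C[C@H](OC(=O)/C(C)=C/C)[C@H]2C(=C)C(=O)O[C@@H]2[C@@H](OO)C(=C)CC(=O)C1 | intermediate
30 | 2α-hydroxy-2β,5β-epidioxy-8α-tigloyloxygermacra-4(15),10(14),11(13)-trien-12,6α-olide | C=C1C[C@H](OC(=O)/C(C)=C/C)[C@H]2C(=C)C(=O)O[C@@H]2[C@H]2OO[C@@](O)(C1)CC2=C | intermediate
31 | 2α-hydroxy-2β,5β-epoxy-8α-tigloyloxygermacra-4(15),10(14),11(13)-trien-12,6α-olide (CNP0307443.2) | C=C1C[C@H](OC(=O)/C(C)=C/C)[C@H]2C(=C)C(=O)O[C@@H]2[C@H]2O[C@@](O)(C1)CC2=C | target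

**Total step count:** 16
**Longest linear sequence:** 16 steps (1 → 31)

**Steps most likely to fail**

1. Step 12 (chromium macrocyclisation). Intermolecular coupling may compete with ring closure, or ring strain may push the aldehyde residue into the axial position of the chair so that the C8 carbinol forms with the 8β configuration. The fallback sets out from 23: the closure is run for the macrocycle alone and the epimeric alcohol, 2,2-(propane-1,3-diyldisulfanediyl)-8β-hydroxygermacra-4E,10(14),11(13)-trien-12,6α-olide F3, is carried on. C8 is then inverted in the ester-forming event itself by a Mitsunobu reaction with tiglic acid (PPh3, DIAD, toluene, 0 °C), which should give the 8α-tiglate and comes back to the route at 27.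

2. Step 15 (Schenck ene reaction). Hydrogen abstraction may occur at C3 instead of C15, oxygen may add to the inner olefin face, or the doubly β,γ-unsaturated ketone may isomerise under irradiation. The fallback sets out from 28: peracid epoxidation (mCPBA, CH2Cl2, 0 °C) from the same outer face should give the 4α,5β-epoxide of 28 F4. Silyl triflate/amidine-mediated isomerisation (TMSOTf, 2,6-lutidine, −78 °C; then DBU) opens the epoxide toward the C15 methyl to the 5β-trimethylsilyloxy-4(15)-ene ketone F5. Mild acid (AcOH–THF–H2O) removes the silyl group and the 5β-hydroxy ketone closes to the hemiketal, coming back to the route at 31.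

3. Step 8 (hydroalumination/hydroxymethylation). The aluminium hydride may over-reduce the ester, or addition may be anti, giving the E hydroxy ester that cannot lactonise. The fallback sets out from 17: palladium-catalysed syn-hydrostannation (Bu3SnH, Pd(PPh3)4, THF) puts tin on C11 and the Z hydroxy ester lactonises to the (5R)-3-(tributylstannyl)butenolide F1. Iododestannylation (I2, CH2Cl2, 0 °C) gives the (5R)-3-iodobutenolide F2. Stille coupling with (tributylstannyl)methanol (Pd(PPh3)4, dioxane, 80 °C) installs the hydroxymethyl group and comes back to the route at 20.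

**Further compounds**

F1 | step 8 | (5R)-5-[(1E)-2-methyl-3-{2-[4-(tert-butyldimethylsilyloxy)-2-methylidenebutyl]-1,3-dithian-2-yl}prop-1-en-1-yl]-3-(tributylstannyl)furan-2(5H)-one | O=C1O[C@H](/C=C(\C)CC2(CC(=C)CCO[Si](C)(C)C(C)(C)C)SCCCS2)C=C1[Sn](CCCC)(CCCC)CCCC
F2 | step 8 | (5R)-3-iodo-5-[(1E)-2-methyl-3-{2-[4-(tert-butyldimethylsilyloxy)-2-methylidenebutyl]-1,3-dithian-2-yl}prop-1-en-1-yl]furan-2(5H)-one | O=C1O[C@H](/C=C(\C)CC2(CC(=C)CCO[Si](C)(C)C(C)(C)C)SCCCS2)C=C1I
F3 | step 12 | 2,2-(propane-1,3-diyldisulfanediyl)-8β-hydroxygermacra-4E,10(14),11(13)-trien-12,6α-olide | C=C1C[C@@H](O)[C@H]2C(=C)C(=O)O[C@@H]2/C=C(\C)CC2(C1)SCCCS2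
F4 | step 15 | 4α,5β-epoxy-2-oxo-8α-tigloyloxygermacra-10(14),11(13)-dien-12,6α-olide | C=C1C[C@H](OC(=O)/C(C)=C/C)[C@H]2C(=C)C(=O)O[C@@H]2[C@H]3O[C@]3(C)CC(=O)C1
F5 | step 15 | 2-oxo-8α-tigloyloxy-5β-(trimethylsilyloxy)germacra-4(15),10(14),11(13)-trien-12,6α-olide | C=C1C[C@H](OC(=O)/C(C)=C/C)[C@H]2C(=C)C(=O)O[C@@H]2[C@@H](O[Si](C)(C)C)C(=C)CC(=O)C1
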